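The rate constants were drawn at random within sensible limits; the result is computed.

Which set-up turns the most of one substrate charge into product, and how much does each one give?

| setting | eta | zeta | alpha | beta |
|---|---|---|---|---|
| substrate | 0.50 M | 0.50 M (fed, over 7.50 h) | 0.50 M | 0.50 M |
| free catalyst | 40 mM | 40 mM | 40 mM | 40 mM |
| remark | a single well-mixed tank run continuously and read at steady state, 15 h in it on average | a stirred flask in which substrate is dosed at a steady rate over 7.50 h without added volume, worked up at 15 h | one stirred flow tank at steady state, fed with the mixture as stated, mean residence time 45.0 h | a closed flask charged with all of it at once and left for 15 h |
| time |  | 15 h |  | 15 h |

    2 catalyst intermediate → spent catalyst (k1 = 0.039 M⁻¹ min⁻¹)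
    substrate + free catalyst ⇌ catalyst intermediate (K2 = 1.3 M⁻¹, k2 = 8.9 M⁻¹ min⁻¹)
    catalyst intermediate → free catalyst + product (k3 = 0.038 min⁻¹)

- the set-up with the highest amount of product at the outlet or at the end, in percent of the substrate put in ("none" if the first two lie within 2 percentage points) (eta / zeta / alpha / beta / none)
- amount of product at the outlet or at the end, in percent of the substrate put in, eta
- amount of product at the outlet or at the end, in percent of the substrate put in, zeta
- amount of product at the outlet or at the end, in percent of the substrate put in, alpha
- amount of product at the outlet or at the end, in percent of the substrate put in, beta

- in percentages every species weighs as the substrate in it: one spent catalyst counts as two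
- a step written with two of one species runs at k times the square of its concentration and takes two of it each time
- the stated concentrations are those of everything mixed, before any reaction; amounts are the same in each set-up
- the feed brings no volume worth counting
- run time (zeta): 15 h

Keep your books on the substrate, the limiting reagent: each mole ends unbound, held on catalyst, locked in spent catalyst, or as product. The held entry cannot pass 8.00% of the charge. Intermediate falls apart faster than it releases product, at 6.85 min⁻¹ against 0.038 min⁻¹, so I take binding as staying close to its equilibrium and release as the rate-limiting step. With 0.650 as binding constant times charge, the starting intermediate goes to spent catalyst at 3.23% of its rate to product, so I first close the books without that entry, as the zero of the scale.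

Then one quantity carries the reckoning: the contact number, the release constant times the binding constant times the catalyst charge times the substrate's average stay, 1.78 for a stay of 15 h, as in eta and beta. It is 5.34 in alpha, and with the mean dose arriving at mid-feed, a rough transfer, 1.33 in zeta. On these books the fraction of substrate left falls, per unit of this number, at that fraction divided by one plus the binding constant times [substrate]. Integrating that for the flasks, and solving the quadratic balance for the tanks, with held substrate counted as unturned, I get 58.3% for eta, 60.5% for zeta, 82.8% for alpha and 72.7% for beta, so alpha leads.

The forecast gives 53.8%, 57.3%, 80.1% and 65.9% in that order, each lower than my figure, picks alpha, and speaks of “a low intermediate level that spares the catalyst”.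

The simulation gives 53.8%, 57.4%, 80.2% and 66.0%, with alpha first, and my figures stand higher than these, by 4.5 percentage points in eta and 6.7 points in beta. Striking out spent catalyst lifts eta to 57.3%, a gain of 3.5 points, against 14 points between alpha and beta. Beta is not at rest at 15.0 h, with 31.5% of its substrate unbound. At ten times the time its contact number is 17.8, and in beta product reads 98.4%, unbound substrate 0% and intermediate 0%, while spent catalyst, 20.1% of the catalyst charge, holds 1.61% of the substrate, which closes the books.

In the neighbour like zeta but with 0.010 M of free catalyst, a quarter of the catalyst in zeta, the contact number falls to 0.333 and the same integration gives 18.8% product. The simulation gives 19.1%, with 80.1% of the substrate unbound.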